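Take the bis adduct of the dawn run: it reads 59.1 % at 1.04 d and 59.8 % at 5.00 d, with a scatter of 0.3 percentage points, so the dawn readings stand still from the first one on. Yet bis adduct and first product together leave 26.7 % of the substrate charged unaccounted for, so read the reagent as the limiting reagent and the 10 d of the new flasks as the same standstill.

| setting | noon | dawn | alpha | eta | zeta |
|---|---|---|---|---|---|
| substrate | 0.050 M | 0.050 M | 0.050 M | 0.050 M | 0.050 M |
| reagent | 0.32 equiv | 1.9 equiv | 0.500 equiv | 2.00 equiv | 3.00 equiv |
| remark | run made earlier | run made earlier |  |  |  |
| time |  |  | 10 d | 10 d | 10 d |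

| run | time / d | bis adduct / % | first product / % |
|---|---|---|---|
| noon | 1.04 | 4.9 | 14.5 |
| noon | 2.08 | 5.2 | 14.8 |
| noon | 3.00 | 4.8 | 14.7 |
| noon | 4.00 | 4.9 | 14.1 |
| noon | 5.00 | 5.6 | 14.3 |
| dawn | 1.04 | 59.1 | 13.9 |
| dawn | 2.08 | 59.9 | 13.6 |
| dawn | 3.00 | 59.9 | 14.2 |
| dawn | 4.00 | 59.6 | 14.3 |
| dawn | 5.00 | 59.8 | 13.5 |

(scatter of a reading: 0.3 percentage points)

- steps that have been proposed: reagent + first product -> bis adduct; reagent + other mono adduct -> bis adduct; substrate + reagent -> first product; substrate + reagent -> other mono adduct; 2 reagent -> self-condensation product

* amount of bis adduct at the end, in percent of the substrate charged, for each flask in turn (alpha, eta, zeta)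

At the last dawn reading, bis adduct with two reagent units each and first product with one hold 70.1 % of the reagent charged. Call this the capture share: reagent units in these two products per unit charged.

Now compare eta with dawn, its neighbour, which differs by 0.100 equiv of reagent. My own reckoning holds the capture share and the first product at dawn's values; noon, with less reagent, reads 14.3 % first product. Eta then binds 1.40 units per substrate. Subtract the first product and divide by two: bis adduct 63.3 %, which is 3.5 points above dawn. In zeta the same share gives 2.10 units, more than the two a substrate can carry, so the share has to fall there, and this reckoning gives no zeta number.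

The forecast gives 11 %, 62 % and 79 % for alpha, eta and zeta, on the ground that “Effective reagent exposure is about 0.69 × equiv in both runs”. For eta it stands below my figure.

The flasks give 10.4 %, 62.9 % and 89.3 % for alpha, eta and zeta, so zeta ends 10 points above the forecast.

    reagent + first product → bis adduct (k = 0.638 L mol⁻¹ min⁻¹)
    reagent + other mono adduct → bis adduct (k = 0.431 L mol⁻¹ min⁻¹)
    substrate + reagent → first product (k = 0.278 L mol⁻¹ min⁻¹)
    substrate + reagent → other mono adduct (k = 0.0956 L mol⁻¹ min⁻¹)
    2 reagent → self-condensation product (k = 0.0734 L mol⁻¹ min⁻¹)

Eta holds 0 % of its reagent at the end, and its bis adduct is the same at 5.00 d and 100 d. Its capture share comes to 69.4 %, against 70.1 % read at dawn. Zeta, with 3.89 % first product, comes to 60.8 %, lower than dawn, and there c(self-condensation product) stands at 0.0287 M.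

The readings stem from a simulated flask for substances that don't exist, noise included.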